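**Plan**

- Retrosynthesis: the two O-benzyl groups come off last and the C7' ketone goes back to a silylated benzylic carbinol. The tetrahydrofuran (O1, C2 aryl, C3 bearing C9H2OH, C4 bearing the C7' aroyl, C5) is then cut at C3–C4, and after that at the C5–O1 ether bond.
- Enabling feature: C3–C4 joins a carbon carrying CH2–O (C3 and C9, the two carbons of a terminal epoxide) to a carbon whose exocyclic neighbour C7' bears both aryl and oxygen (an aryl silyl enol ether). The C2 benzylic ether stereocentre sits directly beside C3.
- Forward: benzylated syringaldehyde and vinylmagnesium bromide give one 1-arylallyl alcohol that is used twice, as the epoxy alcohol (Sharpless kinetic resolution) and, after oxidation, as the aryl vinyl ketone. Oxa-Michael addition joins the two through C5–O1, and enol silylation installs the acceptor.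
- The only ring, the tetrahydrofuran, closes in the radical step (C3–C4). Desilylation, MnO2 oxidation at C7' and hydrogenolysis finish the route.
- Stereochemistry: C2 comes from the tartrate-controlled kinetic resolution. C3 and C4 are relayed from C2 through a chair-like 5-exo transition state (2,3-trans, 3,4-cis). The epoxide carbon and C7' configurations are erased on the way.

Key step: step 7

Remark: Ar = 4-(benzyloxy)-3,5-dimethoxyphenyl. It is assumed that in the Sharpless resolution the aryl group takes the place of the carbinol substituent in the usual model, so that D-(−)-diisopropyl tartrate selects the (S)-allylic alcohol, whose carbinol carbon has the spatial arrangement of C2 of the target.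

**Route**

Step 1
Reactants: 1 syringaldehyde
Product: 2 4-(benzyloxy)-3,5-dimethoxybenzaldehyde
Conditions: BnBr, K2CO3, DMF, 60 °C
Reagents that add atoms: benzyl bromide, BrCc1ccccc1
Why: Williamson O-alkylation of the phenoxide; the benzyl ether should survive the organometallic, Lewis acidic, radical and fluoride steps and leaves by hydrogenolysis at the end.

Step 2
Reactants: 2 4-(benzyloxy)-3,5-dimethoxybenzaldehyde; 3 vinylmagnesium bromide
Product: 4 rac-1-[4-(benzyloxy)-3,5-dimethoxyphenyl]prop-2-en-1-ol
Conditions: CH2=CHMgBr, THF, −20 to 0 °C; aq. NH4Cl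
Reagents that add atoms: vinylmagnesium bromide (compound 3), C=C[Mg]Br
Why: Grignard 1,2-addition to a non-enolisable aryl aldehyde; the racemate is intended, since it feeds both the resolution and the enone.

Step 3
Reactants: 4 rac-1-[4-(benzyloxy)-3,5-dimethoxyphenyl]prop-2-en-1-ol
Product: 5 (R)-[4-(benzyloxy)-3,5-dimethoxyphenyl][(2S)-oxiran-2-yl]methanol
Conditions: Ti(OiPr)4 (10 mol%), D-(−)-diisopropyl tartrate (15 mol%), tBuOOH (0.45 equiv), 4 Å MS, CH2Cl2, −20 °C
Reagents that add atoms: tert-butyl hydroperoxide, CC(C)(C)OO
Why: Sharpless kinetic resolution by asymmetric epoxidation, in which the titanium–D-tartrate catalyst should epoxidise the (S)-enantiomer of 4 much faster than the (R)-enantiomer and with erythro selectivity, so that stopping below half conversion selects the carbinol centre (the future C2) and sets the epoxide carbon by the tartrate, while unreacted (R)-4 is separated by chromatography.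

Step 4
Reactants: 4 rac-1-[4-(benzyloxy)-3,5-dimethoxyphenyl]prop-2-en-1-ol
Product: 6 1-[4-(benzyloxy)-3,5-dimethoxyphenyl]prop-2-en-1-one
Conditions: activated MnO2, CH2Cl2, rt; filtered through Celite, kept cold in solution with a trace of BHT and used at once
Reagents that add atoms: none
Why: MnO2 oxidation of an allylic and benzylic alcohol to the enone; the stereocentre is destroyed, so racemic 4 or the (R)-enriched alcohol recovered from step 3 serves equally.

Step 5
Reactants: 5 (R)-Ar[(2S)-oxiran-2-yl]methanol; 6 aryl vinyl ketone
Product: 7 1-Ar-3-{(R)-Ar[(2S)-oxiran-2-yl]methoxy}propan-1-one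
Conditions: PMe3 (10 mol%), THF, 0 °C to rt, 6 (2 equiv) added slowly
Reagents that add atoms: none
Why: Phosphine-catalysed oxa-Michael addition, in which PMe3 adds to the enone to give a phosphonium enolate that deprotonates the alcohol and the resulting alkoxide adds to a second enone under aprotic conditions that should leave the epoxide and the carbinol configuration untouched.

Step 6
Reactants: 7 1-Ar-3-{(R)-Ar[(2S)-oxiran-2-yl]methoxy}propan-1-one
Product: 8 (Z)-tert-butyldimethylsilyl enol ether of 7, ArC(OTBS)=CH–CH2–O–CH(Ar)(oxiranyl), (R) at the benzylic ether carbon and (S) at the epoxide carbon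
Conditions: TBSOTf, Et3N, CH2Cl2, −78 to −20 °C; NaHCO3 quench; Et3N-deactivated silica
Reagents that add atoms: tert-butyldimethylsilyl trifluoromethanesulfonate, CC(C)(C)[Si](C)(C)OS(=O)(=O)C(F)(F)F
Why: Soft enolisation of an aryl alkyl ketone (O-silylation, then deprotonation by the amine) should give the (Z)-silyl enol ether with aryl and CH2O trans, without a free enolate that could expel the β-alkoxide.

Step 7
Reactants: 8 (Z)-silyl enol ether epoxide
Product: 9 (2S,3R,4R)-2-Ar-3-(hydroxymethyl)-4-[Ar(tert-butyldimethylsilyloxy)methyl]tetrahydrofuran, both C7' epimers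
Conditions: Cp2TiCl2 (2.5 equiv), Mn dust (8 equiv), degassed THF, rt, to give green Cp2TiCl; this solution added dropwise to 8 in THF (0.01 M), rt, Ar; aq. NaH2PO4
Reagents that add atoms: none
Why: Cp2TiCl (trivalent titanium) binds the epoxide oxygen and cleaves the C–O bond homolytically at the more substituted carbon, so the secondary C3 radical forms with the titanium alkoxide on C9 and the epoxide stereocentre is lost; the radical adds to C4 of the enol ether, and the α-siloxybenzyl radical at C7' is captured by a second Cp2TiCl and protonated on work-up. The closest known reaction type is the Nugent–RajanBabu reductive epoxide opening with 5-exo cyclisation onto the styrenyl double bond of cinnamyl ethers, which delivers 2-aryl-3-hydroxymethyl-4-benzyltetrahydrofurans; here the styrene carries an additional siloxy group on the carbon that becomes the radical centre. The tetrahydrofuran closes 5-exo-trig by formation of C3–C4. C3 and C4 are controlled by C2 through a chair-like (Beckwith–Houk) transition state in which the C2 aryl group is pseudo-equatorial and trans to the new exocyclic C4–C7' bond while the CH2O–Ti group on the radical carbon ends cis to it, which should give 2,3-trans-3,4-cis, that is (2S,3R,4R); C7' forms without control and is removed later. The step needs regioselective epoxide opening (secured by the secondary over the primary radical), 5-exo over 6-endo attack (secured by the unsubstituted C4 terminus and the benzylic, oxygen-stabilised product radical) and cyclisation faster than reduction of the C3 radical to an organotitanium that would eliminate to the alkene (secured by the styrene-type acceptor five atoms away together with slow addition of Cp2TiCl at high dilution).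

Step 8
Reactants: 9 silyl ether, both C7' epimers
Product: 10 (2S,3R,4R)-2-Ar-3-(hydroxymethyl)-4-[Ar(hydroxy)methyl]tetrahydrofuran, both C7' epimers
Conditions: TBAF, THF, 0 °C to rt
Reagents that add atoms: none
Why: Fluoride-mediated cleavage of the secondary benzylic silyl ether; no base-sensitive stereocentre is present at this stage and both C7' epimers are carried on together.

Step 9
Reactants: 10 diol, both C7' epimers
Product: 11 {(2S,3R,4R)-2-Ar-3-(hydroxymethyl)tetrahydrofuran-4-yl}(Ar)methanone
Conditions: activated MnO2, CH2Cl2, rt
Reagents that add atoms: none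
Why: MnO2 oxidation is selective for the electron-rich benzylic secondary alcohol over the primary aliphatic C9 alcohol and converges both C7' epimers to one ketone under neutral conditions that should not epimerise C4.

Step 10
Reactants: 11 dibenzyl keto alcohol
Product: 12 ciwujiatone
Conditions: H2 (1 atm), Pd/C (10 wt% Pd), EtOAc, rt, stopped when 11 is consumed
Reagents that add atoms: none
Why: Catalytic hydrogenolysis of the two aryl benzyl ethers under neutral, aprotic conditions, where the p-oxygenated aryl ketone and the benzylic C2–O1 bond should react more slowly and C4 is not exposed to acid or base.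

**Compound list**

1 | syringaldehyde (4-hydroxy-3,5-dimethoxybenzaldehyde) | COc1cc(C=O)cc(OC)c1O | starting material
2 | 4-(benzyloxy)-3,5-dimethoxybenzaldehyde | COc1cc(C=O)cc(OC)c1OCc1ccccc1 | intermediate
3 | vinylmagnesium bromide | C=C[Mg]Br | starting material
4 | rac-1-[4-(benzyloxy)-3,5-dimethoxyphenyl]prop-2-en-1-ol | COc1cc(cc(OC)c1OCc1ccccc1)C(O)C=C | intermediate
5 | (R)-[4-(benzyloxy)-3,5-dimethoxyphenyl][(2S)-oxiran-2-yl]methanol | COc1cc(cc(OC)c1OCc1ccccc1)[C@@H](O)[C@@H]1CO1 | intermediate
6 | 1-[4-(benzyloxy)-3,5-dimethoxyphenyl]prop-2-en-1-one | COc1cc(cc(OC)c1OCc1ccccc1)C(=O)C=C | intermediate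
7 | 1-[4-(benzyloxy)-3,5-dimethoxyphenyl]-3-{(R)-[4-(benzyloxy)-3,5-dimethoxyphenyl][(2S)-oxiran-2-yl]methoxy}propan-1-one | COc1cc(cc(OC)c1OCc1ccccc1)[C@@H](OCCC(=O)c1cc(OC)c(OCc2ccccc2)c(OC)c1)[C@@H]1CO1 | intermediate
8 | tert-butyl{[(1Z)-1-[4-(benzyloxy)-3,5-dimethoxyphenyl]-3-{(R)-[4-(benzyloxy)-3,5-dimethoxyphenyl][(2S)-oxiran-2-yl]methoxy}prop-1-en-1-yl]oxy}dimethylsilane | COc1cc(cc(OC)c1OCc1ccccc1)[C@@H](OC/C=C(\O[Si](C)(C)C(C)(C)C)c1cc(OC)c(OCc2ccccc2)c(OC)c1)[C@@H]1CO1 | intermediate
9 | [(2S,3R,4R)-2-[4-(benzyloxy)-3,5-dimethoxyphenyl]-4-{[4-(benzyloxy)-3,5-dimethoxyphenyl][(tert-butyldimethylsilyl)oxy]methyl}tetrahydrofuran-3-yl]methanol, both C7' epimers | COc1cc(cc(OC)c1OCc1ccccc1)C(O[Si](C)(C)C(C)(C)C)[C@H]1CO[C@H](c2cc(OC)c(OCc3ccccc3)c(OC)c2)[C@H]1CO | intermediate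
10 | (2S,3R,4R)-2-[4-(benzyloxy)-3,5-dimethoxyphenyl]-4-{[4-(benzyloxy)-3,5-dimethoxyphenyl](hydroxy)methyl}-3-(hydroxymethyl)tetrahydrofuran, both C7' epimers | COc1cc(cc(OC)c1OCc1ccccc1)C(O)[C@H]1CO[C@H](c2cc(OC)c(OCc3ccccc3)c(OC)c2)[C@H]1CO | intermediate
11 | {(2S,3R,4R)-2-[4-(benzyloxy)-3,5-dimethoxyphenyl]-3-(hydroxymethyl)tetrahydrofuran-4-yl}[4-(benzyloxy)-3,5-dimethoxyphenyl]methanone | COc1cc(cc(OC)c1OCc1ccccc1)C(=O)[C@H]1CO[C@H](c2cc(OC)c(OCc3ccccc3)c(OC)c2)[C@H]1CO | intermediate
12 | ciwujiatone, {(2S,3R,4R)-2-(4-hydroxy-3,5-dimethoxyphenyl)-3-(hydroxymethyl)tetrahydrofuran-4-yl}(4-hydroxy-3,5-dimethoxyphenyl)methanone | COc1cc(C(=O)[C@H]2CO[C@H](c3cc(OC)c(O)c(OC)c3)[C@H]2CO)cc(OC)c1O | target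

**Count**

Total steps: 10. Longest linear sequence: 9 steps (1, 2, 3, 5, 6, 7, 8, 9, 10 from syringaldehyde); step 4 is a one-step branch from compound 4.

**Steps most likely to fail**

Step 7. The secondary C3 radical may be captured by a second Cp2TiCl and eliminated to the allylic ether before it adds to the electron-rich enol ether. The enol silane may also be cleaved by Lewis acidic titanium or manganese chlorides, or the Z-siloxy substituent may erode the chair preference and with it the 3,4-cis selectivity. The fallback changes the acceptor group. It sets out from 7: the potassium enolate (KN(SiMe3)2, THF, −78 °C) would be O-acetylated with Ac2O to the (Z)-enol acetate F1, which is not Lewis acid-labile and is less electron-rich. The same Cp2TiCl protocol should then close the ring in the same 5-exo sense to the C7' acetate F2. K2CO3 in MeOH would remove the acetyl group, wherever it sits between the C7' and C9 oxygens, and the route is rejoined at diol 10.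

Step 5. The hindered secondary alcohol may add too slowly, so that the vinyl ketone is consumed by phosphine-initiated oligomerisation, or the transient alkoxide may trigger epoxide migration. The fallback replaces catalytic addition to a free enone by a stoichiometric alkoxide reaction with a stable enone reservoir. It sets out from 6, which would be intercepted with Me2NH to the Mannich base F3 and quaternised with MeI to the crystalline ammonium iodide F4. The sodium alkoxide of 5 (NaH, 2.1 equiv in all, THF/DMF, −20 to 0 °C) would be treated portionwise with F4, which releases 6 by loss of NMe3 only as fast as the excess alkoxide captures it. A cold AcOH quench of the enolate returns the route at 7.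

Step 3. The enantiomeric purity of an epoxide taken as the product of a kinetic resolution falls as conversion nears one half. Epoxidation of a terminal vinyl group is also slow, which exposes the electron-rich benzylic epoxy alcohol to the Lewis acidic titanium for a long time. The fallback separates resolution from epoxidation and sets out from 4. Lipase-catalysed acylation (immobilised Candida antarctica lipase B, vinyl acetate, tert-butyl methyl ether, rt) should leave the (S)-alcohol F5 while the (R)-enantiomer is esterified to the acetate F6. Epoxidation of F5 with Ti(OiPr)4, D-(−)-diisopropyl tartrate and tBuOOH is then a matched, reagent-controlled reaction run to full conversion, and it returns the route at 5.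

**Further compounds**

F1 | step 7 | (1Z)-1-[4-(benzyloxy)-3,5-dimethoxyphenyl]-3-{(R)-[4-(benzyloxy)-3,5-dimethoxyphenyl][(2S)-oxiran-2-yl]methoxy}prop-1-en-1-yl acetate | COc1cc(cc(OC)c1OCc1ccccc1)[C@@H](OC/C=C(\OC(C)=O)c1cc(OC)c(OCc2ccccc2)c(OC)c1)[C@@H]1CO1
F2 | step 7 | [4-(benzyloxy)-3,5-dimethoxyphenyl]{(2S,3R,4R)-2-[4-(benzyloxy)-3,5-dimethoxyphenyl]-3-(hydroxymethyl)tetrahydrofuran-4-yl}methyl acetate, both C7' epimers | COc1cc(cc(OC)c1OCc1ccccc1)C(OC(C)=O)[C@H]1CO[C@H](c2cc(OC)c(OCc3ccccc3)c(OC)c2)[C@H]1CO
F3 | step 5 | 1-[4-(benzyloxy)-3,5-dimethoxyphenyl]-3-(dimethylamino)propan-1-one | COc1cc(cc(OC)c1OCc1ccccc1)C(=O)CCN(C)C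
F4 | step 5 | {3-[4-(benzyloxy)-3,5-dimethoxyphenyl]-3-oxopropyl}trimethylammonium iodide | COc1cc(cc(OC)c1OCc1ccccc1)C(=O)CC[N+](C)(C)C.[I-]
F5 | step 3 | (S)-1-[4-(benzyloxy)-3,5-dimethoxyphenyl]prop-2-en-1-ol | COc1cc(cc(OC)c1OCc1ccccc1)[C@@H](O)C=C
F6 | step 3 | (R)-1-[4-(benzyloxy)-3,5-dimethoxyphenyl]prop-2-en-1-yl acetate | COc1cc(cc(OC)c1OCc1ccccc1)[C@H](OC(C)=O)C=C
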